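Ring C is cut at C8–C9. Without C8, C9 is an acetal carbon of the tetrahydrofuran (ring B), and C6–C7(=CH2)–C8 is the footprint of a 2-(silylmethyl)allyl nucleophile. Ionising a ring B acetal therefore lets a tethered allylsilane close the oxonane, set C9 and unveil the C7 methylene in one operation. The precursor already holds rings A, B and D and all other stereocentres; its anomeric group is methoxy instead of acetoxy, a robust acetal laid down midway that survives the oxidation, enolate, borane and silyl triflate steps. Ring A comes from (R)-carvone; C3 is set by hydroxyl-directed epoxidation and lactonising inversion, C4 and C6 by reagent- and chelate-controlled reductions.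

Key step: step 25

Remark: locants are those of the target (carvone C6, C1, C2, C3, C4, C5 become C1, C10, C11, C12, C13, C14); ring B acetals 20–38 are C9 anomer mixtures with one anomer drawn, and 30–33 are C6 epimer mixtures that converge at 34.
Remark: the given structures of target, cyclisation precursor and cyclisation product agree at every stereocentre, so none is altered; only the anomeric leaving group of the precursor is redesigned (methoxy for acetoxy).

Step 1
Reactants: 1 (R)-carvone; 2 (E)-2-methylbut-2-enal
Product: 4 anti-aldol adduct (carvone bearing at C1 a 1-hydroxy-(E)-2-methylbut-2-enyl group trans to the isopropenyl group), via dicyclohexylboron dienolate 3 (not isolated)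
Conditions: (c-C6H11)2BCl, Et3N, Et2O, 0 °C; then 2, −78 °C; H2O2, pH 7 buffer, MeOH, 0 °C
Reagents that add atoms: none
Why: The (E)-enol borinate formed by α′-deprotonation of the enone reacts through a Zimmerman–Traxler chair (boron aldol reaction) and should give the anti C1–C2 adduct, the aldehyde approaching the enolate face opposite to the neighbouring isopropenyl group so that the new side chain is trans to C14–C15.

Step 2
Reactants: 4 anti-aldol adduct
Product: 5 C2 tert-butyldimethylsilyl ether
Conditions: TBSOTf, 2,6-lutidine, CH2Cl2, −78 °C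
Reagents that add atoms: tert-butyldimethylsilyl triflate, CC(C)(C)[Si](C)(C)OS(=O)(=O)C(F)(F)F
Why: Silylation of the secondary alcohol with the silyl triflate is routine; it blocks retro-aldol cleavage in the basic steps that follow and keeps the C2 oxygen apart from the hydroxyl that appears at C12.

Step 3
Reactants: 5 C2 tert-butyldimethylsilyl ether
Product: 6 C11–C12 epoxy ketone (epoxide trans to the isopropenyl group)
Conditions: 30% H2O2, NaOH (aq), MeOH, 0 °C
Reagents that add atoms: hydrogen peroxide, OO
Why: Weitz–Scheffer nucleophilic epoxidation: hydroperoxide adds axially to C12 anti to the C14 isopropenyl group, so the epoxide oxygen should stand trans to it and cis to the C1 side chain, the configuration that the C12–O bond needs for step 6.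

Step 4
Reactants: 6 C11–C12 epoxy ketone
Product: 8 allylic alcohol (C12 hydroxyl; C10=C11 double bond), via hydrazone 7 (not isolated)
Conditions: N2H4·H2O, AcOH (cat.), MeOH, 0 °C to rt
Reagents that add atoms: none
Why: Wharton transposition: the epoxy hydrazone loses N2 and opens the epoxide, which moves the double bond to C10=C11 and leaves the untouched C12–O bond as an allylic alcohol of retained configuration.

Step 5
Reactants: 8 allylic alcohol
Product: 9 C12 tributylstannylmethyl ether
Conditions: KH, Bu3SnCH2I, 18-crown-6, THF, 0 °C to rt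
Reagents that add atoms: (iodomethyl)tributylstannane, CCCC[Sn](CCCC)(CCCC)CI
Why: Williamson etherification of the potassium alkoxide with the iodomethylstannane installs the one-carbon unit that becomes C9.

Step 6
Reactants: 9 C12 tributylstannylmethyl ether
Product: 11 homoallylic alcohol (hydroxymethyl C9 on C10; C11=C12 double bond), via lithiomethyl ether 10 (not isolated)
Conditions: n-BuLi, THF, −78 °C; then H2O
Reagents that add atoms: none
Why: Tin–lithium exchange gives an α-alkoxy carbanion that undergoes the suprafacial [2,3]-Wittig rearrangement (Still variant), so the hydroxymethyl group is delivered to C10 on the face of the pseudoaxial C12–O bond, cis to the C1 side chain, while the alkene moves to C11=C12.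

Step 7
Reactants: 11 homoallylic alcohol
Product: 12 C11–C12 epoxide syn to the hydroxymethyl group
Conditions: VO(acac)2 (cat.), t-BuOOH, CH2Cl2, 0 °C to rt
Reagents that add atoms: tert-butyl hydroperoxide, CC(C)(C)OO
Why: Vanadium-catalysed hydroxyl-directed epoxidation: the homoallylic C9 hydroxyl binds the metal and delivers oxygen to the syn face of C11=C12, whereas the two other alkenes have no free hydroxyl nearby and should not react.

Step 8
Reactants: 12 C11–C12 epoxide
Product: 13 diol (primary C9 hydroxyl; tertiary C11 hydroxyl)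
Conditions: LiEt3BH, THF, 0 °C to rt; then H2O
Reagents that add atoms: none
Why: Hydride opens the trisubstituted epoxide in SN2 fashion at the less substituted C12, which leaves the tertiary C11 alcohol with its oxygen cis to C9 as in the target.

Step 9
Reactants: 13 diol
Product: 14 C9 aldehyde
Conditions: Dess–Martin periodinane, NaHCO3, CH2Cl2, 0 °C
Reagents that add atoms: none
Why: Dess–Martin oxidation converts the primary alcohol to the aldehyde under buffered conditions that should not epimerise C10 or dehydrate the tertiary β-hydroxyl, which itself cannot be oxidised.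

Step 10
Reactants: 14 C9 aldehyde
Product: 15 C9 dimethyl acetal
Conditions: HC(OMe)3, PPTS (cat.), MeOH, rt
Reagents that add atoms: trimethyl orthoformate, COC(OC)OC
Why: Acid-catalysed acetalisation with the orthoformate masks the C9 aldehyde as a base-stable dimethyl acetal that can later be exchanged for the ring B oxygen.

Step 11
Reactants: 15 C9 dimethyl acetal
Product: 17 C16 primary alcohol (C15 set), via B-alkyl-9-BBN 16 (not isolated)
Conditions: 9-BBN, THF, 0 °C to rt; then H2O2, NaOH, 0 °C
Reagents that add atoms: hydrogen peroxide, OO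
Why: Hydroboration–oxidation with 9-BBN selects the 1,1-disubstituted isopropenyl group over the hindered trisubstituted alkene and places oxygen on C16; in the conformer with C14–H eclipsing the alkene the borane should add to the face remote from the branched C1, which gives the C15 configuration of the target (1,2-induction by allylic strain).

Step 12
Reactants: 17 C16 primary alcohol
Product: 18 triol (free C2 hydroxyl)
Conditions: Bu4NF, THF, rt
Reagents that add atoms: none
Why: Fluoride cleaves the silyl ether and frees the C2 hydroxyl that must direct the next epoxidation; the acetal and the alkene are inert.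

Step 13
Reactants: 18 triol
Product: 19 erythro C3–C4 epoxy triol
Conditions: VO(acac)2 (cat.), t-BuOOH, CH2Cl2, 0 °C
Reagents that add atoms: tert-butyl hydroperoxide, CC(C)(C)OO
Why: Vanadium-catalysed directed epoxidation of the allylic alcohol; with a methyl group on the proximal alkene carbon the allylic 1,2-strain model predicts the erythro epoxy alcohol, that is, the C3–O bond anti to the C2–O bond, which is what the later inversion at C3 requires.

Step 14
Reactants: 19 erythro C3–C4 epoxy triol
Product: 20 bicyclic methyl acetal (rings A and B; epoxide and C16 alcohol retained)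
Conditions: PPTS (cat.), CH2Cl2, rt
Reagents that add atoms: none
Why: Mild acid-catalysed transacetalisation: the C2 hydroxyl displaces one methoxy group and closes the five-membered cyclic acetal (ring B), cis-fused because C2 and C9 sit on the same face of ring A, while the epoxide should survive pyridinium tosylate.

Step 15
Reactants: 20 bicyclic methyl acetal
Product: 23 tricyclic hydroxy lactone (rings A B D; C4 carbinol), via aldehyde 21 (not isolated), via epoxy acid 22 (not isolated)
Conditions: TEMPO (cat.), NaOCl (cat.), NaClO2, MeCN, phosphate buffer pH 6.7, 35 °C; then CSA (cat.), CH2Cl2, rt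
Reagents that add atoms: sodium chlorite, [Na+].[O-]Cl=O
Why: Nitroxyl-catalysed chlorite oxidation takes the primary alcohol through the aldehyde to the acid, and acid catalysis then lets the carboxyl group open the epoxide at the tertiary C3 (7-exo, SN2-like, inversion), which closes lactone ring D and sets C3 with its oxygen syn to the C2 oxygen.

Step 16
Reactants: 23 tricyclic hydroxy lactone
Product: 24 C4 methyl ketone
Conditions: Dess–Martin periodinane, NaHCO3, CH2Cl2, rt
Reagents that add atoms: none
Why: Dess–Martin oxidation removes the C4 stereocentre left by the epoxide, which has the wrong configuration, and gives a methyl ketone that can be enolised only at C5.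

Step 17
Reactants: 24 C4 methyl ketone
Product: 25 C11 triethylsilyl ether
Conditions: TESOTf, 2,6-lutidine, CH2Cl2, −78 °C
Reagents that add atoms: triethylsilyl triflate, CC[Si](CC)(CC)OS(=O)(=O)C(F)(F)F
Why: Silyl triflate silylation caps the tertiary C11 hydroxyl so that it cannot quench the Lewis acid or the cation of the key step.

Step 18
Reactants: 26 (2-bromoallyl)trimethylsilane
Product: 28 2-[(trimethylsilyl)methyl]prop-2-enal, via vinyllithium 27 (not isolated)
Conditions: t-BuLi (2 equiv), Et2O, −78 °C; DMF; then H2O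
Reagents that add atoms: N,N-dimethylformamide, CN(C)C=O
Why: Bromine–lithium exchange followed by formylation with DMF (Bouveault aldehyde synthesis) turns the vinyl bromide into the enal that carries C6–C8 and the allylsilane.

Step 19
Reactants: 25 C11 triethylsilyl ether; 28 2-[(trimethylsilyl)methyl]prop-2-enal
Product: 31 C6 trimethylsilyl ether of the aldol adduct (C6 epimers), via lithium enolate 29 (not isolated), via lithium aldolate 30 (not isolated)
Conditions: LiN(iPr)2, THF, −78 °C; 28; then Me3SiCl, −78 to −20 °C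
Reagents that add atoms: chlorotrimethylsilane, C[Si](C)(C)Cl
Why: Kinetic deprotonation can occur only at the C5 methyl group because C3 is quaternary, and aldol addition to the enal forms C5–C6; the C6 configuration is not controlled here and is reset in steps 21 and 22, and in situ silylation keeps the new hydroxyl from directing the next reduction.

Step 20
Reactants: 31 C6 trimethylsilyl ether of the aldol adduct
Product: 33 diol (C4 set; C6 epimers), via silyl ether alcohol 32 (not isolated)
Conditions: (S)-2-methyl-CBS-oxazaborolidine (0.5 equiv), catecholborane, toluene, −78 °C; then citric acid, MeOH, 0 °C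
Reagents that add atoms: none
Why: Corey–Bakshi–Shibata reduction: with the quaternary C3 as the large and the C5 methylene as the small group the (S)-catalyst should deliver hydride to the face that gives the target C4 configuration, the same face that the Felkin–Anh model favours, and acidic methanol then removes the trimethylsilyl group.

Step 21
Reactants: 33 diol
Product: 34 β-hydroxy enone (C6 ketone)
Conditions: MnO2, CH2Cl2, rt
Reagents that add atoms: none
Why: MnO2 oxidises only the allylic C6 alcohol, so both C6 epimers converge on one β-hydroxy enone while the C4 carbinol is untouched.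

Step 22
Reactants: 34 β-hydroxy enone
Product: 35 syn C4/C6 diol
Conditions: Et2BOMe, NaBH4, THF/MeOH (4:1), −78 °C; then MeOH, evaporation
Reagents that add atoms: none
Why: Narasaka–Prasad reduction: the boron chelate between the C4 oxygen and the C6 carbonyl is attacked by external hydride to give the 1,3-syn diol, which sets C6 from C4.

Step 23
Reactants: 35 syn C4/C6 diol
Product: 36 C6 tert-butyldimethylsilyl ether
Conditions: TBSOTf (1.05 equiv), 2,6-lutidine, CH2Cl2, −78 °C
Reagents that add atoms: tert-butyldimethylsilyl triflate, CC(C)(C)[Si](C)(C)OS(=O)(=O)C(F)(F)F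
Why: Silylation at low temperature with one equivalent of silyl triflate should take the allylic C6 hydroxyl selectively, because the C4 hydroxyl is flanked by the quaternary C3.

Step 24
Reactants: 36 C6 tert-butyldimethylsilyl ether; 37 octanoyl chloride
Product: 38 allylsilane methyl acetal (cyclisation precursor)
Conditions: pyridine, DMAP (cat.), CH2Cl2, 0 °C to rt
Reagents that add atoms: none
Why: DMAP-catalysed acylation with the acid chloride esterifies the remaining hindered C4 hydroxyl.

Step 25
Reactants: 38 allylsilane methyl acetal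
Product: 40 bis-silyl ether of the target, via oxocarbenium triflate 39 (not isolated)
Conditions: Me3SiOTf, 2,6-di-tert-butyl-4-methylpyridine, CH2Cl2 (0.001 M), −78 to −40 °C
Reagents that add atoms: none
Why: Me3SiOTf abstracts the anomeric methoxy group and both C9 anomers give the same planar ring B oxocarbenium ion 39; the terminal alkene carbon of the allylsilane (future C8) adds to C9 and the β-silyl cation loses silicon, which forms C8–C9 and places the exocyclic methylene on C7 (intramolecular Hosomi–Sakurai reaction). The closest known reaction type is the Lewis-acid allylation of 2-alkoxytetrahydrofurans by allylsilanes and its intramolecular oxocarbenium–allylsilane variants used for medium-ring ethers. Ring C closes in a nine-membered mode that is endo with respect to the allylsilane alkene, the C=O+ bond being part of ring B. The new stereocentre C9 is fixed by the tether, which hangs from C2 on the face of ring B opposite to ring A and can reach only that face, the same face that the C10–C11 bond leaves open. The step needs cyclisation to outrun protodesilylation and intermolecular allylation, which millimolar dilution, a hindered pyridine base and the high nucleophilicity of a 1,1-disubstituted allylsilane should secure; the ester carbonyls are too far from C9 to take part.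

Step 26
Reactants: 40 bis-silyl ether of the target
Product: 41 target
Conditions: HF·pyridine, pyridine, THF, 0 °C to rt
Reagents that add atoms: none
Why: Fluoride cleaves the secondary tert-butyldimethylsilyl and the tertiary triethylsilyl ether in one operation; the pyridine buffer should prevent acyl migration from O4 to O6 and ionisation of the allylic or tertiary alcohols.

Compound list
1 | (R)-carvone | CC(=C)[C@@H]1CC=C(C)C(=O)C1 | starting material
2 | (E)-2-methylbut-2-enal | C/C=C(\C)C=O | starting material
3 | dicyclohexylboron dienolate of carvone (B–O on C10; C1=C10 enolate bond) | CC(=C)[C@@H]1CC=C(C)C(OB(C2CCCCC2)C2CCCCC2)=C1 | intermediate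
4 | anti-aldol adduct; C1 side chain trans to isopropenyl, C2 carbinol | C/C=C(\C)[C@@H](O)[C@H]1[C@H](C(C)=C)CC=C(C)C1=O | intermediate
5 | C2 tert-butyldimethylsilyl ether of 4 | C/C=C(\C)[C@@H](O[Si](C)(C)C(C)(C)C)[C@H]1[C@H](C(C)=C)CC=C(C)C1=O | intermediate
6 | C11–C12 epoxy ketone, epoxide trans to isopropenyl | C/C=C(\C)[C@@H](O[Si](C)(C)C(C)(C)C)[C@H]1[C@H](C(C)=C)C[C@H]2O[C@@]2(C)C1=O | intermediate
7 | hydrazone of 6 | C/C=C(\C)[C@@H](O[Si](C)(C)C(C)(C)C)[C@H]1[C@H](C(C)=C)C[C@H]2O[C@@]2(C)C1=NN | intermediate
8 | allylic alcohol, C12 hydroxyl cis to the C1 side chain, C10=C11 | C/C=C(\C)[C@@H](O[Si](C)(C)C(C)(C)C)[C@H]1[C@H](C(C)=C)C[C@@H](O)C(C)=C1 | intermediate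
9 | C12 tributylstannylmethyl ether | C/C=C(\C)[C@@H](O[Si](C)(C)C(C)(C)C)[C@H]1[C@H](C(C)=C)C[C@@H](OC[Sn](CCCC)(CCCC)CCCC)C(C)=C1 | intermediate
10 | C12 lithiomethyl ether | C/C=C(\C)[C@@H](O[Si](C)(C)C(C)(C)C)[C@H]1[C@H](C(C)=C)C[C@@H](OC[Li])C(C)=C1 | intermediate
11 | homoallylic alcohol, CH2OH (C9) on C10 cis to the C1 side chain, C11=C12 | C/C=C(\C)[C@@H](O[Si](C)(C)C(C)(C)C)[C@H]1[C@H](C(C)=C)CC=C(C)[C@H]1CO | intermediate
12 | C11–C12 epoxide syn to CH2OH | C/C=C(\C)[C@@H](O[Si](C)(C)C(C)(C)C)[C@H]1[C@H](C(C)=C)C[C@H]2O[C@@]2(C)[C@H]1CO | intermediate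
13 | diol, C9 primary and C11 tertiary hydroxyl (C11–O cis to C9) | C/C=C(\C)[C@@H](O[Si](C)(C)C(C)(C)C)[C@H]1[C@H](C(C)=C)CC[C@@](C)(O)[C@H]1CO | intermediate
14 | C9 aldehyde | C/C=C(\C)[C@@H](O[Si](C)(C)C(C)(C)C)[C@H]1[C@H](C(C)=C)CC[C@@](C)(O)[C@H]1C=O | intermediate
15 | C9 dimethyl acetal | C/C=C(\C)[C@@H](O[Si](C)(C)C(C)(C)C)[C@H]1[C@H](C(C)=C)CC[C@@](C)(O)[C@H]1C(OC)OC | intermediate
16 | B-(C16-alkyl)-9-borabicyclo[3.3.1]nonane | C/C=C(\C)[C@@H](O[Si](C)(C)C(C)(C)C)[C@H]1[C@H]([C@@H](C)CB2C3CCCC2CCC3)CC[C@@](C)(O)[C@H]1C(OC)OC | intermediate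
17 | C16 primary alcohol, C15 as in the target | C/C=C(\C)[C@@H](O[Si](C)(C)C(C)(C)C)[C@H]1[C@H]([C@@H](C)CO)CC[C@@](C)(O)[C@H]1C(OC)OC | intermediate
18 | triol with free C2, C11 and C16 hydroxyls | C/C=C(\C)[C@@H](O)[C@H]1[C@H]([C@@H](C)CO)CC[C@@](C)(O)[C@H]1C(OC)OC | intermediate
19 | erythro C3–C4 epoxy triol (trans epoxide, C3–O anti to C2–O) | C[C@@H]1O[C@@]1(C)[C@@H](O)[C@H]1[C@H]([C@@H](C)CO)CC[C@@](C)(O)[C@H]1C(OC)OC | intermediate
20 | cis-fused ring A/ring B methyl acetal with epoxide and C16 alcohol | C[C@@H]1O[C@@]1(C)[C@H]2O[C@H](OC)[C@H]3[C@@H]2[C@H]([C@@H](C)CO)CC[C@@]3(C)O | intermediate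
21 | C16 aldehyde | C[C@@H]1O[C@@]1(C)[C@H]2O[C@H](OC)[C@H]3[C@@H]2[C@H]([C@@H](C)C=O)CC[C@@]3(C)O | intermediate
22 | C16 acid (epoxy acid) | C[C@@H]1O[C@@]1(C)[C@H]2O[C@H](OC)[C@H]3[C@@H]2[C@H]([C@@H](C)C(=O)O)CC[C@@]3(C)O | intermediate
23 | tricyclic hydroxy lactone, rings A, B, D; 1-hydroxyethyl on C3 | C[C@H](O)[C@]1(C)OC(=O)[C@H](C)[C@@H]2CC[C@@](C)(O)[C@H]3[C@@H](OC)O[C@H]1[C@@H]23 | intermediate
24 | C4 methyl ketone | CC(=O)[C@]1(C)OC(=O)[C@H](C)[C@@H]2CC[C@@](C)(O)[C@H]3[C@@H](OC)O[C@H]1[C@@H]23 | intermediate
25 | C11 triethylsilyl ether of 24 | CC(=O)[C@]1(C)OC(=O)[C@H](C)[C@@H]2CC[C@@](C)(O[Si](CC)(CC)CC)[C@H]3[C@@H](OC)O[C@H]1[C@@H]23 | intermediate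
26 | (2-bromoallyl)trimethylsilane | C[Si](C)(C)CC(Br)=C | starting material
27 | [3-(trimethylsilyl)prop-1-en-2-yl]lithium | C[Si](C)(C)CC([Li])=C | intermediate
28 | 2-[(trimethylsilyl)methyl]prop-2-enal | C[Si](C)(C)CC(=C)C=O | intermediate
29 | lithium enolate of 25 (C4=C5) | C=C(O[Li])[C@]1(C)OC(=O)[C@H](C)[C@@H]2CC[C@@](C)(O[Si](CC)(CC)CC)[C@H]3[C@@H](OC)O[C@H]1[C@@H]23 | intermediate
30 | lithium aldolate, C6 epimers | C=C(C[Si](C)(C)C)C(O[Li])CC(=O)[C@]1(C)OC(=O)[C@H](C)[C@@H]2CC[C@@](C)(O[Si](CC)(CC)CC)[C@H]3[C@@H](OC)O[C@H]1[C@@H]23 | intermediate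
31 | C6 trimethylsilyl ether of the aldol adduct, C6 epimers | C=C(C[Si](C)(C)C)C(O[Si](C)(C)C)CC(=O)[C@]1(C)OC(=O)[C@H](C)[C@@H]2CC[C@@](C)(O[Si](CC)(CC)CC)[C@H]3[C@@H](OC)O[C@H]1[C@@H]23 | intermediate
32 | C4 alcohol, C6 trimethylsilyl ether, C6 epimers | C=C(C[Si](C)(C)C)C(O[Si](C)(C)C)C[C@@H](O)[C@]1(C)OC(=O)[C@H](C)[C@@H]2CC[C@@](C)(O[Si](CC)(CC)CC)[C@H]3[C@@H](OC)O[C@H]1[C@@H]23 | intermediate
33 | C4/C6 diol, C4 as in the target, C6 epimers | C=C(C[Si](C)(C)C)C(O)C[C@@H](O)[C@]1(C)OC(=O)[C@H](C)[C@@H]2CC[C@@](C)(O[Si](CC)(CC)CC)[C@H]3[C@@H](OC)O[C@H]1[C@@H]23 | intermediate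
34 | β-hydroxy enone, C6 ketone | C=C(C[Si](C)(C)C)C(=O)C[C@@H](O)[C@]1(C)OC(=O)[C@H](C)[C@@H]2CC[C@@](C)(O[Si](CC)(CC)CC)[C@H]3[C@@H](OC)O[C@H]1[C@@H]23 | intermediate
35 | syn C4/C6 diol | C=C(C[Si](C)(C)C)[C@@H](O)C[C@@H](O)[C@]1(C)OC(=O)[C@H](C)[C@@H]2CC[C@@](C)(O[Si](CC)(CC)CC)[C@H]3[C@@H](OC)O[C@H]1[C@@H]23 | intermediate
36 | C6 tert-butyldimethylsilyl ether, free C4 hydroxyl | C=C(C[Si](C)(C)C)[C@@H](O[Si](C)(C)C(C)(C)C)C[C@@H](O)[C@]1(C)OC(=O)[C@H](C)[C@@H]2CC[C@@](C)(O[Si](CC)(CC)CC)[C@H]3[C@@H](OC)O[C@H]1[C@@H]23 | intermediate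
37 | octanoyl chloride | CCCCCCCC(=O)Cl | starting material
38 | allylsilane methyl acetal, cyclisation precursor | C=C(C[Si](C)(C)C)[C@@H](O[Si](C)(C)C(C)(C)C)C[C@@H](OC(=O)CCCCCCC)[C@]1(C)OC(=O)[C@H](C)[C@@H]2CC[C@@](C)(O[Si](CC)(CC)CC)[C@H]3[C@@H](OC)O[C@H]1[C@@H]23 | intermediate
39 | ring B oxocarbenium triflate | C=C(C[Si](C)(C)C)[C@@H](O[Si](C)(C)C(C)(C)C)C[C@@H](OC(=O)CCCCCCC)[C@]1(C)OC(=O)[C@H](C)[C@@H]2CC[C@@](C)(O[Si](CC)(CC)CC)[C@H]3C=[O+][C@H]1[C@@H]23.[O-]S(=O)(=O)C(F)(F)F | intermediate
40 | bis-silyl ether of the target (O6 tert-butyldimethylsilyl, O11 triethylsilyl) | C=C1C[C@@H]2O[C@H]3[C@H]4[C@@H](CC[C@@](C)(O[Si](CC)(CC)CC)[C@H]42)[C@@H](C)C(=O)O[C@@]3(C)[C@H](OC(=O)CCCCCCC)C[C@@H]1O[Si](C)(C)C(C)(C)C | intermediate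
41 | target | C=C1C[C@@H]2O[C@H]3[C@H]4[C@@H](CC[C@@](C)(O)[C@H]42)[C@@H](C)C(=O)O[C@@]3(C)[C@H](OC(=O)CCCCCCC)C[C@@H]1O | target

Total step count: 26. Longest linear sequence: 25 steps (steps 1–17 and 19–26); step 18 makes the side branch.

Steps most likely to fail

Step 25. The strain of the nine-membered transition state may slow ring closure so much that protodesilylation of the allylsilane, loss of the C10 proton from the oxocarbenium ion, or intermolecular allylation takes over. The fallback makes C8–C9 without ring strain and closes ring C at C6–C7 instead; it sets out from 25 and comes back at 41. Ketone 25 is allylated at C9 by (2-bromoallyl)trimethylsilane 26 in an intermolecular Hosomi–Sakurai reaction (Me3SiOTf, CH2Cl2, −78 °C), the nucleophile entering anti to the ring A bond at C10, to give the 2-bromoallyl adduct F1. A Mukaiyama-type reaction of the methyl ketone with trimethyl orthoformate (Me3SiOTf, iPr2NEt) gives the β-keto dimethyl acetal F2. Corey–Bakshi–Shibata reduction as in step 20 gives the C4 alcohol F3, and acylation as in step 24 gives the octanoate F4. Mild hydrolysis of the acetal (LiBF4, wet MeCN) gives the aldehyde F5. Intramolecular Nozaki–Hiyama–Kishi coupling (CrCl2, NiCl2 cat., DMSO, high dilution) closes the oxonane to the allylic alcohol F6, whose C6 configuration is expected to follow from the ring conformation. HF·pyridine then gives 41.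

Step 11. Facial selectivity of the hydroboration may be poor, which would give a mixture of C15 epimers that no later step corrects. The fallback replaces substrate control by catalyst control; it sets out from 15 and comes back at 17. Copper hydride catalysis (Cu(OAc)2, DTBM-SEGPHOS, pinacolborane, THF) places boron on C16 under ligand control and gives the pinacol boronate F7, which NaBO3 oxidises to 17. The ligand antipode is chosen to match the required C15 configuration.

Step 4. Hydrazone formation at the hindered ketone between C1 and the epoxide may be slow, so that reduction or decomposition competes with the fragmentation. The fallback reaches the same transposition by a radical route; it sets out from 6 and comes back at 8. Luche reduction (NaBH4, CeCl3·7H2O, MeOH) gives the epoxy alcohol F8, and 1,1′-thiocarbonyldiimidazole with DMAP gives its thiocarbonylimidazolide F9. With Bu3SnH and AIBN in toluene at 80 °C the C10 radical opens the epoxide and the alkoxyl radical is reduced, which gives 8.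

Further compounds
F1 | step 25 | C9 2-bromoallyl adduct of ketone 25 | CC(=O)[C@]1(C)OC(=O)[C@H](C)[C@@H]2CC[C@@](C)(O[Si](CC)(CC)CC)[C@H]3[C@H](CC(Br)=C)O[C@H]1[C@@H]23
F2 | step 25 | β-keto dimethyl acetal | COC(OC)CC(=O)[C@]1(C)OC(=O)[C@H](C)[C@@H]2CC[C@@](C)(O[Si](CC)(CC)CC)[C@H]3[C@H](CC(Br)=C)O[C@H]1[C@@H]23
F3 | step 25 | C4 alcohol | COC(OC)C[C@@H](O)[C@]1(C)OC(=O)[C@H](C)[C@@H]2CC[C@@](C)(O[Si](CC)(CC)CC)[C@H]3[C@H](CC(Br)=C)O[C@H]1[C@@H]23
F4 | step 25 | C4 octanoate | COC(OC)C[C@@H](OC(=O)CCCCCCC)[C@]1(C)OC(=O)[C@H](C)[C@@H]2CC[C@@](C)(O[Si](CC)(CC)CC)[C@H]3[C@H](CC(Br)=C)O[C@H]1[C@@H]23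
F5 | step 25 | C6 aldehyde | O=CC[C@@H](OC(=O)CCCCCCC)[C@]1(C)OC(=O)[C@H](C)[C@@H]2CC[C@@](C)(O[Si](CC)(CC)CC)[C@H]3[C@H](CC(Br)=C)O[C@H]1[C@@H]23
F6 | step 25 | O11 triethylsilyl ether of the target | C=C1C[C@@H]2O[C@H]3[C@H]4[C@@H](CC[C@@](C)(O[Si](CC)(CC)CC)[C@H]42)[C@@H](C)C(=O)O[C@@]3(C)[C@H](OC(=O)CCCCCCC)C[C@@H]1O
F7 | step 11 | C16 pinacol boronate | C/C=C(\C)[C@@H](O[Si](C)(C)C(C)(C)C)[C@H]1[C@H]([C@@H](C)CB2OC(C)(C)C(C)(C)O2)CC[C@@](C)(O)[C@H]1C(OC)OC
F8 | step 4 | C10 epoxy alcohol | C/C=C(\C)[C@@H](O[Si](C)(C)C(C)(C)C)[C@H]1[C@H](C(C)=C)C[C@H]2O[C@@]2(C)C1O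
F9 | step 4 | C10 O-thiocarbonylimidazolide | C/C=C(\C)[C@@H](O[Si](C)(C)C(C)(C)C)[C@H]1[C@H](C(C)=C)C[C@H]2O[C@@]2(C)C1OC(=S)n1ccnc1
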